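The numbers in the tables were generated by integration with constants of no real substance.

The slowness of the blue flask struck me first: at 40.0 min free monomer was still sinking while monomer in chains stood still, and I had to say what it would hold at 80 min.

the same everywhere: free monomer 1.6 M; initiator 74 mM

|  | impurity | remark | time |
|---|---|---|---|
| blue | 27 mM | the very flask that is asked about, followed so far |  |
| teal | 14 mM | run made earlier |  |
| flask | 27 mM |  | 80 min |

- blue (time / min: monomer in chains / %, free monomer / %): 3.00: 7.3, 89.5; 5.00: 12.1, 84.9; 8.00: 15.7, 80.1; 12.0: 14.2, 79.2; 15.0: 14.2, 77.8; 25.0: 14.8, 71.7; 40.0: 14.6, 67.2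
- teal (time / min: monomer in chains / %, free monomer / %): 3.00: 10.7, 86.3; 8.00: 15.2, 78.8; 15.0: 16.8, 75.7; 25.0: 17.7, 70.1; 30.0: 19.4, 67.3; 40.0: 17.7, 63.8; 60.0: 17.0, 55.1

(readings scatter by 1 percentage point)

1. average number of monomer units in a chain (chains begun, living or dead) at 80 min
2. part of the free monomer that has reacted at 80 min

- the average divides the monomer in chains by the number of chains begun, living and dead together
- the numbers in the tables scatter with a standard deviation of 1 percentage point
- the earlier runs do not show the number of chains; that part of a forecast is a guess

I laid out a ladder of time scales, fastest first. On the top rung I assumed that impurity destroys initiator, one for one, before chains start. Impurity is the smaller charge, the limiting reagent of that reaction, so its balance leaves the chains begun, initiator charged minus impurity charged, 47.0 mM in the blue flask and 60.0 mM in the teal run. No run counts chains, so this is a guess, but the plateaus of monomer in chains, 14.4% in blue and 17.7% in teal, stand in a ratio of 0.814 against 0.783 for the chains. On the second rung, the readings of monomer in chains in the blue flask had stopped rising by about 8.00 min; the third rung was a first-order loss of free monomer making no chains, whose half-life I read from teal as 98.2 min, so that rise ended sooner than one such half-life. So I reckoned 4.92 units per chain and, running on from the last blue reading, 49.3% reacted. The forecast gave 4.6 and 49%, its chains a little shorter than mine, “suggesting impurity removes initiator”.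

The flask gave 4.82 and 49.3%.

    free monomer + initiator → living end + monomer in chains (k = 0.0150 L mol⁻¹ s⁻¹)
    free monomer + living end → monomer in chains + living end, rate k2*[living end]*[free monomer] (k = 0.0305 L mol⁻¹ s⁻¹)
    monomer in chains + living end → free monomer + living end, rate k3*[living end] as long as [monomer in chains] is above zero (k = 0.0223 s⁻¹)
    initiator + impurity → spent initiator A (k = 158 L mol⁻¹ s⁻¹)
    living end → dead end B (k = 0.00556 s⁻¹)
    free monomer → uncatalysed product (k = 1.09 × 10⁻⁴ s⁻¹)

At 80 min the blue flask had not come to rest, though its chains had: dead end B stood at 0.0470 M, the 47.0 mM of the balance, and living end at 1.59 × 10⁻¹³ M. The same balance gives 6.00 mM for a neighbour charged with 0.068 M of impurity, which held 0.00600 M of dead end B and an average of 5.51. In the blue flask, free monomer was still 50.7%, and the half-life of the whole flask's slowest mode, as it stood then, was 106 min. By 800 min the average stayed 4.82, while uncatalysed product rose from 35.1% to 85.4% and the part reacted reached 99.5%.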